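**Assumption:** the target has no stereocentres, so "single enantiomer" does not apply; the only stereo-element is the (E)-enone C=C, which Step 4 sets. Compound numbers follow the forward route.

**Retrosynthetic overview**
- Cleave the enone Cα=Cβ bond (Claisen–Schmidt) into a chromenyl methyl ketone (A-ring) and a 3-prenyl-4-hydroxybenzaldehyde (B-ring), the latter carried as its MOM ether.
- The A-ring fragment comes from 2,4-dihydroxyacetophenone and prenal by condensation/oxa-6π-electrocyclisation; this forms the only new ring (the 2H-pyran) at the outset.
- The B-ring fragment comes from ortho C-prenylation of 4-hydroxybenzaldehyde, then MOM protection.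
- Endgame: aldol condensation sets the E-alkene, then mild acid removes the MOM group.

**Route**

Step 1
Reactants: 1, 2,4-dihydroxyacetophenone; 2, 3-methylbut-2-enal (prenal)
Product: 3, 1-(5-hydroxy-2,2-dimethyl-2H-chromen-6-yl)ethan-1-one (angular chromene; the OH ortho to the acetyl stays free and H-bonded)
Conditions: prenal (2 equiv), pyridine, 120 °C, sealed tube, 18 h
Reagents that add atoms: 3-methylbut-2-enal, CC(C)=CC=O
Why: Pyridine-mediated Knoevenagel-type condensation at C3 (the most nucleophilic carbon, between the two oxygens) gives an o-quinone methide dienone that closes by oxa-6π-electrocyclisation through the non-chelated 4-OH, giving the 5-hydroxy-6-acetyl chromene regioselectively.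

Step 2
Reactants: 4, 4-hydroxybenzaldehyde; 5, prenyl bromide (1-bromo-3-methylbut-2-ene)
Product: 6, 4-hydroxy-3-(3-methylbut-2-en-1-yl)benzaldehyde
Conditions: KOH (1.1 equiv), H2O, prenyl bromide (1.0 equiv), rt, 24–48 h; chromatography (modest yield expected, roughly 30–40%; unreacted 4 recovered)
Reagents that add atoms: prenyl bromide, CC(C)=CCBr
Why: Ambident phenoxide alkylation; in water the strongly solvated oxygen favours ortho C-alkylation (SN2 at the primary allylic carbon, so the prenyl group is linear), and the neutral O-prenyl ether by-product is removed by base extraction.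

Step 3
Reactants: 6; 7, chloromethyl methyl ether (MOMCl)
Product: 8, 4-(methoxymethoxy)-3-(3-methylbut-2-en-1-yl)benzaldehyde
Conditions: MOMCl (1.5 equiv), i-Pr2NEt, CH2Cl2, 0 °C → rt
Reagents that add atoms: chloromethyl methyl ether, COCCl
Why: Standard O-alkylation to the MOM acetal masks the phenol so the aldehyde is not deactivated as a para-phenoxide in the basic aldol step; aldehyde and prenyl are untouched.

Step 4
Reactants: 3; 8
Product: 9, (E)-1-(5-hydroxy-2,2-dimethyl-2H-chromen-6-yl)-3-[4-(methoxymethoxy)-3-(3-methylbut-2-en-1-yl)phenyl]prop-2-en-1-one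
Conditions: KOH (5 equiv, 50% aq.), EtOH, 0 °C → rt, 24–48 h; cold dilute HCl to pH ~5
Reagents that add atoms: none (both partners are the reactants)
Why: Claisen–Schmidt condensation of the methyl ketone enolate with a non-enolisable aldehyde; reversible aldol addition and E1cB dehydration give the thermodynamic (E)-enone only, and the MOM ether, chromene and prenyl group are base-stable.

Step 5
Reactants: 9
Product: 10, paratocarpin B, (E)-1-(5-hydroxy-2,2-dimethyl-2H-chromen-6-yl)-3-[4-hydroxy-3-(3-methylbut-2-en-1-yl)phenyl]prop-2-en-1-one
Conditions: 3 M aq. HCl/MeOH (1:5), 40 °C, 2–4 h, TLC-monitored, protected from light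
Reagents that add atoms: none
Why: Acid-catalysed acetal hydrolysis removes the MOM group under conditions mild and short enough to avoid prenyl-phenol cyclisation to a chroman or chalcone-to-flavanone closure; the E-alkene is unaffected.

**Compound list**
1 | 2,4-dihydroxyacetophenone | CC(=O)c1ccc(O)cc1O | starting material
2 | 3-methylbut-2-enal (prenal) | CC(C)=CC=O | starting material
3 | 1-(5-hydroxy-2,2-dimethyl-2H-chromen-6-yl)ethan-1-one | CC(=O)c1ccc2c(c1O)C=CC(C)(C)O2 | intermediate
4 | 4-hydroxybenzaldehyde | O=Cc1ccc(O)cc1 | starting material
5 | prenyl bromide | CC(C)=CCBr | starting material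
6 | 4-hydroxy-3-(3-methylbut-2-en-1-yl)benzaldehyde | CC(C)=CCc1cc(C=O)ccc1O | intermediate
7 | chloromethyl methyl ether (MOMCl) | COCCl | starting material (reagent)
8 | 4-(methoxymethoxy)-3-(3-methylbut-2-en-1-yl)benzaldehyde | CC(C)=CCc1cc(C=O)ccc1OCOC | intermediate
9 | (E)-MOM-protected chalcone | CC(C)=CCc1cc(/C=C/C(=O)c2ccc3c(c2O)C=CC(C)(C)O3)ccc1OCOC | intermediate
10 | paratocarpin B | CC(C)=CCc1cc(/C=C/C(=O)c2ccc3c(c2O)C=CC(C)(C)O3)ccc1O | target

**Total steps:** 5 (convergent).
**Longest linear sequence:** 4 steps (4 → 6 → 8 → 9 → 10).

**Steps most likely to fail, with fallbacks**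
1. **Step 2, C-prenylation:** O-alkylation and bis-prenylation compete and the yield is low. Fallback: regiospecific ortho-prenylation by a different mechanism. O-alkylate 4 to the 1,1-dimethylpropargyl ether, semi-hydrogenate (Lindlar) to the 1,1-dimethylallyl ether, then thermal aromatic Claisen rearrangement delivers the linear ortho-prenyl phenol 6.
2. **Step 5, acidic MOM removal:** the ortho-prenyl phenol can cyclise to a 2,2-dimethylchroman, or the chalcone can close to a flavanone. Fallback: change the protecting group to an allyl ether (allyl bromide/K2CO3 in Step 3), removed under neutral conditions with Pd(PPh3)4 and a scavenger such as morpholine, so no acid is used.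
3. **Step 4, Claisen–Schmidt:** the chelated 2'-hydroxy ketone reacts sluggishly as its phenoxide, and prolonged base can give Michael or flavanone by-products. Fallback: a two-stage directed aldol. Form the dianion of 3 with LiHMDS (2.2 equiv, THF, −78 °C), add 8 to give the β-hydroxy ketone, then dehydrate separately (MsCl/Et3N) to the (E)-enone.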